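Atom labels used throughout: C1 is the ring carbon carrying the (E)-but-2-en-2-yl group, C2 the methyl-bearing alkene carbon, C3 the alkene CH, C4 and C9 the ring-fusion carbons (C4 next to C3, C9 next to C10), C5 and C6 the ring-B methylenes, C7 the sulfated carbon, C8 the methyl-bearing carbon, C10 the carbon carrying the acid chain C11–C15. Ring A is C1, C2, C3, C4, C9, C10; ring B is C4 to C9.

## Structural features

- The target is a cis-fused bicyclo[4.4.0]decene: ring A is a cyclohexene with a trisubstituted, methyl-bearing C2=C3 double bond, ring B is a cyclohexane, and both fusion hydrogens (C4, C9) lie on the same face.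
- Six stereocentres are present. Five are contiguous (C1, C10, C9, C8, C7) and the sixth, C4, is bonded to C9.
- The butenyl group on C1 is trans to the (2E,4E)-penta-2,4-dienoic acid chain on C10, the C8 methyl is trans to the C9–C10 bond, and the C7 sulfate is cis to the C8 methyl.
- Fragile groups are the secondary alkyl hydrogen sulfate (lost in acid), the dienoic acid (conjugate acceptor, E/Z-labile), the bis-allylic C1–H between C2=C3 and the butenyl alkene, and C10 once C11 is a carbonyl.
- The real difficulty is the dense C1–C10–C9–C8–C7 array wrapped around a cis ring fusion, with C1 and C10 flanked only by unsaturated branches, together with keeping the C2=C3 alkene exactly next to C4.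
- The key step uses the fact that alkene carbon C3 is bonded to fusion carbon C4 while C2–C1–C10 links it to C9. An alkenyl unit tethered from C9 can add across a ring-B C4=C5 alkene, which forms C3–C4, closes ring A in the 6-exo mode and can only give the cis fusion.
- C5 and C6 are unfunctionalised in the target, so an alkene left there by the ring closure is harmless and removable.

## Logic of the disconnections

**42 ⇒ 41 ⇒ 39.** The acid is first masked at C15 and then the O–S bond at C7 is cut. The hydrogen sulfate is the most labile group and cannot meet fluoride, hydride, oxidant or palladium, so it goes on last. Everything before 41 is then neutral and chromatographable. The forward sulfation must act at oxygen only (retention at C7), and the final hydrolysis must cleave an ester beside a sulfate monoester.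

**39 ⇒ 38 ⇒ 36 + 37.** The C7 silyl ether is restored and the C11=C12 double bond is cut. This is the one skeletal bond that separates the unsaturated acid arm from the stereochemically dense core. Four carbons and both E-alkenes come from 37. The forward olefination must be E-selective and must not equilibrate C10 of 36.

**36 ⇒ 35 ⇒ 34 ⇒ 33.** No skeletal bond is cut: C11 goes back to the ester level and the C5=C6 alkene is re-introduced. 33 is what the ring closure delivers. The forward reduction must distinguish the cis-disubstituted C5=C6 alkene from two trisubstituted alkenes.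

**33 ⇒ 32.** The C3–C4 bond is cut. This opens ring A, removes the C4 stereocentre and leaves a monocyclic ring B carrying an acyclic side chain. The forward step needs a (Z)-iodoalkene at C2=C3, a ring-B alkene at C4=C5, addition on the face bearing C10, and hydride loss toward C6 only.

**32 ⇒ 30 ⇒ 26.** After the ester methyl, the C1–C10 bond is cut as a [3,3] shift, which restores an allylic ester C–O bond and moves the butenyl alkene one position. C1 and C10 are adjacent stereocentres with no polar handle other than C11. The cut splits the molecule into two halves of similar size and lets one carbinol stereocentre control two carbon stereocentres. The forward step needs a chair transition state, a (Z)-ketene acetal and an (E)-allylic ester.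

**26 ⇒ 16 + 25.** The acyl C11–O bond is cut, which is a plain esterification in the forward sense.

**25 ⇒ 24 ⇒ 21 + 22; 21 ⇒ 17 + 18 + 19.** The carbinol C–H bond, the trisubstituted alkene next to it, and then the C2–CH3 and C3–I bonds are cut. The iodoalkene geometry is fixed in the first step of this branch instead of being created beside the sensitive C1–H later. Enantiocontrol is needed at one ketone only.

**16 ⇒ 14 ⇒ 12 ⇒ 11 ⇒ 9.** These are functional-group changes only: acid to ester, silyl ether to alcohol, C7 alcohol to ketone, ketone to ketal. The C7 configuration must come from a face-selective reduction next to the C8 methyl, and the ketone must be released without conjugating the C4=C5 alkene.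

**9 ⇒ 5.** The C4=C5 alkene is traded for a C4 carbonyl with a C5=C6 alkene. This gives an enone whose α′ carbon is C9. The forward step must delete the carbonyl and shift the alkene in one reductive transposition.

**5 ⇒ 3 + 4; 3 ⇒ 1 + 2.** The C9–C10 and C8–CH3 bonds are cut. Both lie α and β to the C4 carbonyl of a symmetric dienone. This leads to achiral 1. It requires an enantioselective conjugate addition (C8) and a trans-selective alkylation (C9).

## Other disconnections considered

**Alternative 1:** anionic oxy-Cope.
- Cut and forward step: the C4–C5 bond of ring B is cut as a [3,3] shift. The potassium alkoxide of bridged vinyl carbinol A1 (KH, 18-crown-6) would break C2–C7, form C4–C5 and give, after protonation, octalinone A2.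
- In favour: the shift is concerted and suprafacial on a rigid bicycle, so the cis fusion is a geometric necessity. On this point it equals the chosen plan.
- It is better than the chosen plan in one respect: ring B arrives saturated at C5–C6 with the C7 carbonyl in place and the C2=C3 alkene cannot migrate. No alkene has to be removed afterwards and no alkene walking has to be suppressed.
- Against: A1 concentrates six stereocentres, including a quaternary bridgehead (C2) and a tertiary carbinol (C7) whose vinyl group must sit over the C3=C4 bridge. Its bicyclic ketone parent needs a Diels–Alder reaction of a 5,6-disubstituted 1-methylcyclohexa-1,3-diene in which regiochemistry, facial selectivity and the C8 methyl must all be controlled at once, and no obvious catalytic source of absolute configuration exists for it.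
- The later C7 reduction would be run on a flexible cis-decalin, where facial bias is less predictable than on the monocyclic ketone of the chosen route.
- Step economy: about one step fewer after the key step, probably more before it.

**Alternative 2:** quinone monoketal Diels–Alder.
- Cut and forward step: C4–C5 and C8–C9 are cut together. The unsubstituted alkene of monoketal A3 would add diene A4 under a chiral oxazaborolidinium Lewis acid, and mild acid would then give enedione A5.
- In favour: it is catalytic and enantioselective and sets both fusion centres in the first carbon–carbon bond-forming event from two achiral pieces. In speed to the bicyclic core, and in having the fusion configuration set by a catalyst in the ring-forming step itself, it is better than the chosen plan.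
- The cis fusion is as secure as in the chosen plan, and is so equal on that point.
- Against: A5 carries a ketone at C3 and a ketal at C10 that the target lacks, its ring-A alkene is C1=C2 and not C2=C3, and the C8 methyl, the C1 butenyl group, the C10 chain and the C7 centre are all still missing.
- Installing them means conjugate addition at C1, regioselective conversion of the C3 ketone into the C2=C3 alkene, homologation at C10 with a new C10–H centre, regioselective methylation at C8 against C6, and C7 reduction. Four stereocentres would rest on substrate control in a cis-decalin dione.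
- Step economy: a superior opening but a clearly longer sequence overall. The chosen route uses the same class of starting material but as ring B, where its oxygen atoms fall on C7 and on a carbonyl that is removed in one step.

**Alternative 3:** intramolecular Hosomi–Sakurai.
- Cut and forward step: the C9–C10 bond is cut. TiCl4 would activate the enone of allylsilane enone A6 and the silane would attack C9 through C10 to give vinyl octalinone A7.
- In favour: ring A closes while C9 and C10 are created, and C8 follows on protonation and equilibration. That is three stereocentres in the key step against one in the chosen plan.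
- After the key step the vinyl group on C10 is a short way from the dienoate (cross-metathesis or two conventional steps). On step count after the key step this alternative is better than the chosen plan, and it needs no halide and no palladium.
- Against: a six-membered ring closing onto the β-carbon is not geometrically forced to be cis-fused, and the C10 configuration depends on silane geometry and on the synclinal or antiperiplanar approach next to the remote C1 centre.
- The C1–H of A6 is flanked by three alkenes, so a strong Lewis acid invites protodesilylation, alkene migration or ionisation. The neutral palladium conditions of the chosen plan are gentler on this position.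
- The C4 centre of A6 is γ to the enone carbonyl (vinylogous enolisation) and carries a Z-trisubstituted alkenyl group. It and C1 would need two unrelated asymmetric steps.
- Overall: more is set in the key step but with weaker guarantees; the chosen plan sets only C4 but with certainty.

Key step: step 14

## Remarks before the steps

- **Check of the key-step structures.** Iodide 32 and diene 33 were compared centre by centre with 42. C1, C10, C9, C8 and C7 have the same spatial arrangement in all three, and the (Z)-iodoalkene is the geometry a ring alkene requires. No configurational correction is needed. The CIP label at C9 switches between R and S along the route only because substituent priorities change.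
- **Design of the cyclisation precursor.**
 - C11 is carried as the methyl ester, the oxidation level at which the rearrangement delivers it. The skeleton is unchanged, two operations are saved, and no oxidative ether cleavage is needed next to the bis-allylic C1–H.
 - C7 stays a silyl ether, because after cyclisation it is allylic and an ester there would ionise with zerovalent palladium.
 - The iodoalkene comes from a building block of fixed Z geometry. Making it from a C2 methyl ketone would place a carbonyl beside the bis-allylic C1–H (epimerisation, conjugation), and ketone iodomethylenation gives no Z control.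
- **Assumption.** The target is taken as the free hydrogen sulfate and carboxylic acid as drawn; it would be stored as its disodium salt and protonated just before use.
- **Conventions.** Metal enolates, alkoxides and phosphonate anions that are simply deprotonated forms of numbered compounds, and organopalladium species inside the catalytic cycle, are described in the Why lines and are not numbered. Every other species formed and consumed in one flask is numbered.

## Route

Step 1
Reactants: 1 4,4-dimethoxycyclohexa-2,5-dien-1-one; 2 dimethylzinc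
Product: 3 (5R)-4,4-dimethoxy-5-methylcyclohex-2-en-1-one
Conditions: Me2Zn (1.5 equiv), Cu(OTf)2 (2 mol%), (S)-binaphthol N,N-bis[(R)-1-phenylethyl]phosphoramidite (4 mol%), PhMe, −25 °C; aq. NH4Cl
Reagents that add atoms: dimethylzinc, C[Zn]C
Why: Copper-catalysed asymmetric conjugate addition of a dialkylzinc to a benzoquinone monoketal, a known desymmetrisation of 4,4-disubstituted cyclohexadienones; the chiral copper–phosphoramidite complex differentiates the two enantiotopic faces of either alkene and sets C8 (ligand antipode chosen for 5R, sense to be confirmed on 3), and the mono-adduct is a poorer acceptor than 1.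

Step 2
Reactants: 3 (5R)-4,4-dimethoxy-5-methylcyclohex-2-en-1-one; 4 methyl bromoacetate
Product: 5 methyl 2-[(1R,6R)-5,5-dimethoxy-6-methyl-2-oxocyclohex-3-en-1-yl]acetate
Conditions: LiN(i-Pr)2 (1.05 equiv), THF, −78 °C; then 4 (1.3 equiv), DMPU, −78 → −30 °C
Reagents that add atoms: methyl bromoacetate, COC(=O)CBr
Why: Kinetic α′-enolisation of a cyclohexenone (C7 is a ketal, so no γ-deprotonation is possible) followed by SN2 alkylation; the electrophile should approach C9 anti to the adjacent C8 methyl and give the trans isomer, which is also the more stable one if any equilibration occurs.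

Step 3
Reactants: 5 methyl 2-[(1R,6R)-5,5-dimethoxy-6-methyl-2-oxocyclohex-3-en-1-yl]acetate; 6 4-methylbenzenesulfonohydrazide
Product: 9 methyl 2-[(1S,6R)-5,5-dimethoxy-6-methylcyclohex-2-en-1-yl]acetate, via tosylhydrazone 7 (not isolated), via allylic diazene 8 (not isolated)
Conditions: 6 (1.1 equiv), MeOH, 25 °C; evaporate; catecholborane (2 equiv), CHCl3, 0 °C; then NaOAc·3H2O, 60 °C
Reagents that add atoms: 4-methylbenzenesulfonohydrazide, Cc1ccc(cc1)S(=O)(=O)NN (its nitrogen is carried only in 7 and 8; nothing but hydrogen remains in 9)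
Why: Reductive 1,3-transposition of an enone tosylhydrazone: 1,2-hydride addition by catecholborane, acetate-induced loss of sulfinate to the allylic diazene and retro-ene loss of N2 deliver hydrogen to C6 and leave the alkene at C4=C5. C8 and C9 are not involved, and the ester and ketal should tolerate the neutral borane.

Step 4
Reactants: 9 methyl 2-[(1S,6R)-5,5-dimethoxy-6-methylcyclohex-2-en-1-yl]acetate; 10 water
Product: 11 methyl 2-[(1S,6R)-6-methyl-5-oxocyclohex-2-en-1-yl]acetate
Conditions: pyridinium p-toluenesulfonate (0.2 equiv), acetone/H2O (9:1), 25 °C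
Reagents that add atoms: water, O
Why: Mild acid-catalysed hydrolysis of a dimethyl ketal; weak acid at room temperature should leave the β,γ-alkene unconjugated, as in the oxalic acid hydrolysis of Birch-type enol ethers, and C8 keeps the favoured trans relationship to C9.

Step 5
Reactants: 11 methyl 2-[(1S,6R)-6-methyl-5-oxocyclohex-2-en-1-yl]acetate
Product: 12 methyl 2-[(1S,5S,6R)-5-hydroxy-6-methylcyclohex-2-en-1-yl]acetate
Conditions: LiBH(s-Bu)3 (1.2 equiv), THF, −78 °C; aq. NH4Cl
Reagents that add atoms: none
Why: Hindered trialkylborohydride reduction: the bulky hydride attacks along the equatorial trajectory, away from the pseudo-axial hydrogen on C9, and gives the axial alcohol cis to the equatorial C8 methyl (7S), as in reductions of 2-methylcyclohexanones and cyclohex-3-enones. The methyl ester is inert at −78 °C.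

Step 6
Reactants: 12 methyl 2-[(1S,5S,6R)-5-hydroxy-6-methylcyclohex-2-en-1-yl]acetate; 13 tert-butyldimethylsilyl trifluoromethanesulfonate
Product: 14 methyl 2-[(1S,5S,6R)-5-[(tert-butyldimethylsilyl)oxy]-6-methylcyclohex-2-en-1-yl]acetate
Conditions: 13 (1.3 equiv), 2,6-lutidine (2 equiv), CH2Cl2, −78 → 0 °C
Reagents that add atoms: tert-butyldimethylsilyl trifluoromethanesulfonate, CC(C)(C)[Si](C)(C)OS(=O)(=O)C(F)(F)F
Why: O-silylation of a hindered axial secondary alcohol with the silyl triflate and a non-nucleophilic base; no stereocentre is touched.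

Step 7
Reactants: 14 methyl 2-[(1S,5S,6R)-5-[(tert-butyldimethylsilyl)oxy]-6-methylcyclohex-2-en-1-yl]acetate; 15 lithium hydroxide
Product: 16 2-[(1S,5S,6R)-5-[(tert-butyldimethylsilyl)oxy]-6-methylcyclohex-2-en-1-yl]acetic acid
Conditions: LiOH (3 equiv), THF/MeOH/H2O (3:1:1), 25 °C; then 1 M HCl to pH 3–4, 0 °C
Reagents that add atoms: lithium hydroxide, [Li+].[OH-]
Why: Saponification of an unhindered methyl ester; the secondary silyl ether survives hydroxide and a brief cold acidification.

Step 8
Reactants: 17 prop-2-yn-1-ol; 18 methylmagnesium bromide; 19 iodine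
Product: 21 (2Z)-3-iodo-2-methylprop-2-en-1-ol, via cyclic alkenylmagnesium alkoxide 20 (not isolated)
Conditions: MeMgBr (2.5 equiv), CuI (10 mol%), THF/Et2O, −20 → 25 °C; then I2 (1.3 equiv), −20 → 0 °C; aq. NH4Cl
Reagents that add atoms: methylmagnesium bromide, C[Mg]Br; iodine, II
Why: Copper-catalysed anti-carbomagnesiation of propargyl alcohol directed by the magnesium alkoxide gives the five-membered chelate, whose C–Mg bond is iodinated with retention. Oxygen-bearing carbon and iodine therefore end up cis (Z), the geometry ring A needs at C2=C3.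

Step 9
Reactants: 21 (2Z)-3-iodo-2-methylprop-2-en-1-ol; 22 3-(triphenyl-λ5-phosphanylidene)butan-2-one
Product: 24 (3E,5Z)-6-iodo-3,5-dimethylhexa-3,5-dien-2-one, via (2Z)-3-iodo-2-methylprop-2-enal 23 (not isolated)
Conditions: MnO2 (10 equiv), CH2Cl2, 25 °C, dark; filter through Celite onto 22 (1.5 equiv); 40 °C
Reagents that add atoms: 3-(triphenyl-λ5-phosphanylidene)butan-2-one, CC(=O)C(C)=P(c1ccccc1)(c1ccccc1)c1ccccc1
Why: Allylic oxidation by MnO2 followed by Wittig olefination with a stabilised acyl ylide, which is E-selective. The aldehyde is not isolated because Z-3-iodoenals isomerise on handling.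

Step 10
Reactants: 24 (3E,5Z)-6-iodo-3,5-dimethylhexa-3,5-dien-2-one
Product: 25 (2S,3E,5Z)-6-iodo-3,5-dimethylhexa-3,5-dien-2-ol
Conditions: (R)-1-methyl-3,3-diphenyltetrahydro-1H,3H-pyrrolo[1,2-c][1,3,2]oxazaborole (0.2 equiv), catecholborane (1.5 equiv), PhMe, −78 → −40 °C
Reagents that add atoms: none
Why: Corey–Bakshi–Shibata reduction: the ketone binds the oxazaborolidine–borane with the larger dienyl group away from the catalyst, so the (R)-catalyst should give the (S)-carbinol by analogy with aryl and alkenyl methyl ketones. Catecholborane at low temperature avoids hydroboration, and the alkenyl iodide is inert.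

Step 11
Reactants: 16 2-[(1S,5S,6R)-5-[(tert-butyldimethylsilyl)oxy]-6-methylcyclohex-2-en-1-yl]acetic acid; 25 (2S,3E,5Z)-6-iodo-3,5-dimethylhexa-3,5-dien-2-ol
Product: 26 (2S,3E,5Z)-6-iodo-3,5-dimethylhexa-3,5-dien-2-yl 2-[(1S,5S,6R)-5-[(tert-butyldimethylsilyl)oxy]-6-methylcyclohex-2-en-1-yl]acetate
Conditions: N,N'-dicyclohexylcarbodiimide (1.2 equiv), 4-(dimethylamino)pyridine (0.1 equiv), CH2Cl2, 0 → 25 °C
Reagents that add atoms: none
Why: Steglich esterification through the O-acylisourea and acylpyridinium ion; the allylic C–O bond is not broken, so the carbinol configuration is kept.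

Step 12
Reactants: 26 (2S,3E,5Z)-6-iodo-3,5-dimethylhexa-3,5-dien-2-yl 2-[(1S,5S,6R)-5-[(tert-butyldimethylsilyl)oxy]-6-methylcyclohex-2-en-1-yl]acetate; 27 chlorotrimethylsilane
Product: 30 (2S,3S,4E)-2-[(1S,5S,6R)-5-[(tert-butyldimethylsilyl)oxy]-6-methylcyclohex-2-en-1-yl]-3-[(1Z)-1-iodoprop-1-en-2-yl]-4-methylhex-4-enoic acid, via (Z)-silyl ketene acetal 28 (not isolated), via trimethylsilyl ester 29 (not isolated)
Conditions: LiN(i-Pr)2 (1.15 equiv), THF/DMPU (3:1), −78 °C; Me3SiCl (1.5 equiv), −78 → 25 °C; 1 M HCl, 0 °C
Reagents that add atoms: chlorotrimethylsilane, C[Si](C)(C)Cl (silicon is carried only in 28 and 29; 30 keeps no reagent atom)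
Why: Ireland–Claisen rearrangement; enolisation in THF–DMPU favours the Z(O) enolate and hence the (Z)-ketene acetal. In the chair transition state the carbinol methyl and the cyclohexenyl group are both equatorial, so the (S)-carbinol is relayed to C1 (3S), the enolate geometry sets C10 (2S) syn to it, and the new butenyl alkene is E.

Step 13
Reactants: 30 (2S,3S,4E)-2-[(1S,5S,6R)-5-[(tert-butyldimethylsilyl)oxy]-6-methylcyclohex-2-en-1-yl]-3-[(1Z)-1-iodoprop-1-en-2-yl]-4-methylhex-4-enoic acid; 31 (trimethylsilyl)diazomethane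
Product: 32 methyl (2S,3S,4E)-2-[(1S,5S,6R)-5-[(tert-butyldimethylsilyl)oxy]-6-methylcyclohex-2-en-1-yl]-3-[(1Z)-1-iodoprop-1-en-2-yl]-4-methylhex-4-enoate
Conditions: Me3SiCHN2 (1.5 equiv), PhMe/MeOH (4:1), 0 °C
Reagents that add atoms: (trimethylsilyl)diazomethane, C[Si](C)(C)C=[N+]=[N-]
Why: O-methylation of the carboxylic acid by diazomethane released from Me3SiCHN2 and methanol; reaction is at carboxylate oxygen, so the hindered and epimerisable C10 is not touched.

Step 14
Reactants: 32 methyl (2S,3S,4E)-2-[(1S,5S,6R)-5-[(tert-butyldimethylsilyl)oxy]-6-methylcyclohex-2-en-1-yl]-3-[(1Z)-1-iodoprop-1-en-2-yl]-4-methylhex-4-enoate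
Product: 33 methyl (1S,2S,4aS,7S,8R,8aS)-2-[(2E)-but-2-en-2-yl]-7-[(tert-butyldimethylsilyl)oxy]-3,8-dimethyl-1,2,4a,7,8,8a-hexahydronaphthalene-1-carboxylate
Conditions: Pd(OAc)2 (10 mol%), PPh3 (30 mol%), Ag2CO3 (2 equiv), MeCN, 70 °C, degassed
Reagents that add atoms: none
Why: Intramolecular Heck reaction; the closest known case is the 6-exo cyclisation of alkenyl halides onto cyclohexenes to give cis-fused bicycles. Zerovalent palladium, formed from Pd(OAc)2 and PPh3, inserts into the C3–I bond with retention of the Z geometry, and Ag2CO3 removes iodide so that the cationic alkenylpalladium binds the C4=C5 alkene. Syn carbopalladation in the 6-exo-trig mode forms C3–C4 and closes ring A (C1, C2, C3, C4, C9, C10), leaving palladium on C5. The new stereocentre C4 is set by the tether: the chain is anchored on C9, so C3 can reach only the alkene face on which C10 sits, which makes the fusion cis (4aS). Because C3 and palladium add to the same face, the C4 hydrogen is anti to palladium and syn β-hydride elimination can only use a hydrogen on C6, which gives the C5=C6 alkene. The step needs control of where that alkene stays: rapid capture of the hydridopalladium species by Ag2CO3 should limit re-addition and migration toward C7, and the C7 silyl ether cannot ionise as an allylic leaving group. The butenyl alkene is too close to compete (4-exo or 5-endo), and the C2=C3 alkene arrives with its methyl group and geometry intact.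

Step 15
Reactants: 33 methyl (1S,2S,4aS,7S,8R,8aS)-2-[(2E)-but-2-en-2-yl]-7-[(tert-butyldimethylsilyl)oxy]-3,8-dimethyl-1,2,4a,7,8,8a-hexahydronaphthalene-1-carboxylate
Product: 34 methyl (1S,2S,4aS,7S,8R,8aS)-2-[(2E)-but-2-en-2-yl]-7-[(tert-butyldimethylsilyl)oxy]-3,8-dimethyl-1,2,4a,5,6,7,8,8a-octahydronaphthalene-1-carboxylate
Conditions: 2-nitrobenzenesulfonohydrazide (6 equiv), Et3N, CH2Cl2, 25 °C
Reagents that add atoms: none
Why: Concerted syn transfer of H2 from diimide generated in the flask; the cis-disubstituted C5=C6 alkene should react much faster than the two trisubstituted alkenes, and no stereocentre is formed or touched.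

Step 16
Reactants: 34 methyl (1S,2S,4aS,7S,8R,8aS)-2-[(2E)-but-2-en-2-yl]-7-[(tert-butyldimethylsilyl)oxy]-3,8-dimethyl-1,2,4a,5,6,7,8,8a-octahydronaphthalene-1-carboxylate
Product: 35 [(1S,2S,4aS,7S,8R,8aR)-2-[(2E)-but-2-en-2-yl]-7-[(tert-butyldimethylsilyl)oxy]-3,8-dimethyl-1,2,4a,5,6,7,8,8a-octahydronaphthalen-1-yl]methanol
Conditions: (i-Bu)2AlH (2.5 equiv), CH2Cl2, −78 → 0 °C; aq. potassium sodium tartrate
Reagents that add atoms: none
Why: Hydride reduction of an ester to the primary alcohol; silyl ether and alkenes are inert, and C10 is not enolised.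

Step 17
Reactants: 35 [(1S,2S,4aS,7S,8R,8aR)-2-[(2E)-but-2-en-2-yl]-7-[(tert-butyldimethylsilyl)oxy]-3,8-dimethyl-1,2,4a,5,6,7,8,8a-octahydronaphthalen-1-yl]methanol
Product: 36 (1S,2S,4aS,7S,8R,8aS)-2-[(2E)-but-2-en-2-yl]-7-[(tert-butyldimethylsilyl)oxy]-3,8-dimethyl-1,2,4a,5,6,7,8,8a-octahydronaphthalene-1-carbaldehyde
Conditions: Dess–Martin periodinane (1.3 equiv), NaHCO3, CH2Cl2, 0 → 25 °C
Reagents that add atoms: none
Why: Dess–Martin oxidation under buffered, non-basic conditions stops at the aldehyde and should not epimerise C10.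

Step 18
Reactants: 36 (1S,2S,4aS,7S,8R,8aS)-2-[(2E)-but-2-en-2-yl]-7-[(tert-butyldimethylsilyl)oxy]-3,8-dimethyl-1,2,4a,5,6,7,8,8a-octahydronaphthalene-1-carbaldehyde; 37 ethyl (2E)-4-(diethoxyphosphoryl)but-2-enoate
Product: 38 ethyl (2E,4E)-5-[(1S,2S,4aS,7S,8R,8aR)-2-[(2E)-but-2-en-2-yl]-7-[(tert-butyldimethylsilyl)oxy]-3,8-dimethyl-1,2,4a,5,6,7,8,8a-octahydronaphthalen-1-yl]penta-2,4-dienoate
Conditions: 37 (1.5 equiv), LiN(SiMe3)2 (1.4 equiv), THF, −78 °C; then 36, −78 → 0 °C
Reagents that add atoms: ethyl (2E)-4-(diethoxyphosphoryl)but-2-enoate, CCOC(=O)/C=C/CP(=O)(OCC)OCC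
Why: Vinylogous Horner–Wadsworth–Emmons olefination: the pre-formed lithium anion attacks through its α-carbon (C12) and syn loss of phosphate gives the new C11=C12 alkene E, while the 2E geometry comes with the reagent. Low temperature and the absence of free base protect C10.

Step 19
Reactants: 38 ethyl (2E,4E)-5-[(1S,2S,4aS,7S,8R,8aR)-2-[(2E)-but-2-en-2-yl]-7-[(tert-butyldimethylsilyl)oxy]-3,8-dimethyl-1,2,4a,5,6,7,8,8a-octahydronaphthalen-1-yl]penta-2,4-dienoate
Product: 39 ethyl (2E,4E)-5-[(1S,2S,4aS,7S,8R,8aR)-2-[(2E)-but-2-en-2-yl]-7-hydroxy-3,8-dimethyl-1,2,4a,5,6,7,8,8a-octahydronaphthalen-1-yl]penta-2,4-dienoate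
Conditions: HF·pyridine, pyridine, THF, 0 → 25 °C
Reagents that add atoms: none
Why: Fluoride-driven Si–O cleavage; buffered HF·pyridine should leave the dienoate and the trisubstituted alkenes alone, and the C7–O bond is not broken.

Step 20
Reactants: 39 ethyl (2E,4E)-5-[(1S,2S,4aS,7S,8R,8aR)-2-[(2E)-but-2-en-2-yl]-7-hydroxy-3,8-dimethyl-1,2,4a,5,6,7,8,8a-octahydronaphthalen-1-yl]penta-2,4-dienoate; 40 sulfur trioxide–pyridine complex
Product: 41 ethyl (2E,4E)-5-[(1S,2S,4aS,7S,8R,8aR)-2-[(2E)-but-2-en-2-yl]-3,8-dimethyl-7-(sulfooxy)-1,2,4a,5,6,7,8,8a-octahydronaphthalen-1-yl]penta-2,4-dienoate (handled as its sodium salt)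
Conditions: SO3·pyridine (5 equiv), pyridine, 25 → 40 °C; aq. NaHCO3
Reagents that add atoms: sulfur trioxide–pyridine complex, O=S(=O)([O-])[n+]1ccccc1
Why: O-sulfation of a secondary alcohol; the new bond is O–S, so C7 keeps its configuration, and the neutral complex does not touch the dienoate.

Step 21
Reactants: 41 ethyl (2E,4E)-5-[(1S,2S,4aS,7S,8R,8aR)-2-[(2E)-but-2-en-2-yl]-3,8-dimethyl-7-(sulfooxy)-1,2,4a,5,6,7,8,8a-octahydronaphthalen-1-yl]penta-2,4-dienoate; 15 lithium hydroxide
Product: 42 (2E,4E)-5-[(1S,2S,4aS,7S,8R,8aR)-2-[(2E)-but-2-en-2-yl]-3,8-dimethyl-7-(sulfooxy)-1,2,4a,5,6,7,8,8a-octahydronaphthalen-1-yl]penta-2,4-dienoic acid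
Conditions: LiOH (5 equiv), THF/MeOH/H2O, 25 °C; then cold 0.5 M HCl to pH 2, immediate reversed-phase isolation
Reagents that add atoms: lithium hydroxide, [Li+].[OH-]
Why: Saponification of the ethyl dienoate; a monoalkyl sulfate anion resists hydroxide, and a brief cold acidification should give the diacid without solvolysis at C7.

## Compound list

1 | 4,4-dimethoxycyclohexa-2,5-dien-1-one | COC1(OC)C=CC(=O)C=C1 | starting material
2 | dimethylzinc | C[Zn]C | starting material
3 | (5R)-4,4-dimethoxy-5-methylcyclohex-2-en-1-one | COC1(OC)C=CC(=O)C[C@H]1C | intermediate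
4 | methyl bromoacetate | COC(=O)CBr | starting material
5 | methyl 2-[(1R,6R)-5,5-dimethoxy-6-methyl-2-oxocyclohex-3-en-1-yl]acetate | COC(=O)C[C@H]1C(=O)C=CC(OC)(OC)[C@@H]1C | intermediate
6 | 4-methylbenzenesulfonohydrazide | Cc1ccc(cc1)S(=O)(=O)NN | starting material
7 | methyl 2-[(1R,6R)-5,5-dimethoxy-6-methyl-2-{2-[(4-methylphenyl)sulfonyl]hydrazinylidene}cyclohex-3-en-1-yl]acetate | COC(=O)C[C@H]1C(=NNS(=O)(=O)c2ccc(C)cc2)C=CC(OC)(OC)[C@@H]1C | intermediate
8 | methyl 2-[(1R,6R)-2-diazenyl-5,5-dimethoxy-6-methylcyclohex-3-en-1-yl]acetate (diazenyl carbon of either configuration) | COC(=O)C[C@H]1C(N=N)C=CC(OC)(OC)[C@@H]1C | intermediate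
9 | methyl 2-[(1S,6R)-5,5-dimethoxy-6-methylcyclohex-2-en-1-yl]acetate | COC(=O)C[C@H]1C=CCC(OC)(OC)[C@@H]1C | intermediate
10 | water | O | starting material
11 | methyl 2-[(1S,6R)-6-methyl-5-oxocyclohex-2-en-1-yl]acetate | COC(=O)C[C@H]1C=CCC(=O)[C@@H]1C | intermediate
12 | methyl 2-[(1S,5S,6R)-5-hydroxy-6-methylcyclohex-2-en-1-yl]acetate | COC(=O)C[C@H]1C=CC[C@H](O)[C@@H]1C | intermediate
13 | tert-butyldimethylsilyl trifluoromethanesulfonate | CC(C)(C)[Si](C)(C)OS(=O)(=O)C(F)(F)F | starting material
14 | methyl 2-[(1S,5S,6R)-5-[(tert-butyldimethylsilyl)oxy]-6-methylcyclohex-2-en-1-yl]acetate | COC(=O)C[C@H]1C=CC[C@H](O[Si](C)(C)C(C)(C)C)[C@@H]1C | intermediate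
15 | lithium hydroxide | [Li+].[OH-] | starting material
16 | 2-[(1S,5S,6R)-5-[(tert-butyldimethylsilyl)oxy]-6-methylcyclohex-2-en-1-yl]acetic acid | OC(=O)C[C@H]1C=CC[C@H](O[Si](C)(C)C(C)(C)C)[C@@H]1C | intermediate
17 | prop-2-yn-1-ol | C#CCO | starting material
18 | methylmagnesium bromide | C[Mg]Br | starting material
19 | iodine | II | starting material
20 | 4-methyl-2,5-dihydro-1,2-oxamagnesole (cyclic alkenylmagnesium alkoxide) | CC1=C[Mg]OC1 | intermediate
21 | (2Z)-3-iodo-2-methylprop-2-en-1-ol | OC/C(C)=C\I | intermediate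
22 | 3-(triphenyl-λ5-phosphanylidene)butan-2-one | CC(=O)C(C)=P(c1ccccc1)(c1ccccc1)c1ccccc1 | starting material
23 | (2Z)-3-iodo-2-methylprop-2-enal | O=C/C(C)=C\I | intermediate
24 | (3E,5Z)-6-iodo-3,5-dimethylhexa-3,5-dien-2-one | CC(=O)/C(C)=C/C(C)=C\I | intermediate
25 | (2S,3E,5Z)-6-iodo-3,5-dimethylhexa-3,5-dien-2-ol | C[C@H](O)/C(C)=C/C(C)=C\I | intermediate
26 | (2S,3E,5Z)-6-iodo-3,5-dimethylhexa-3,5-dien-2-yl 2-[(1S,5S,6R)-5-[(tert-butyldimethylsilyl)oxy]-6-methylcyclohex-2-en-1-yl]acetate | C[C@H](OC(=O)C[C@H]1C=CC[C@H](O[Si](C)(C)C(C)(C)C)[C@@H]1C)/C(C)=C/C(C)=C\I | intermediate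
27 | chlorotrimethylsilane | C[Si](C)(C)Cl | starting material
28 | trimethyl{[(1Z)-1-{[(2S,3E,5Z)-6-iodo-3,5-dimethylhexa-3,5-dien-2-yl]oxy}-2-[(1S,5S,6R)-5-[(tert-butyldimethylsilyl)oxy]-6-methylcyclohex-2-en-1-yl]ethenyl]oxy}silane (trimethylsilyloxy cis to the cyclohexenyl group) | C[C@H](O/C(O[Si](C)(C)C)=C/[C@H]1C=CC[C@H](O[Si](C)(C)C(C)(C)C)[C@@H]1C)/C(C)=C/C(C)=C\I | intermediate
29 | trimethylsilyl (2S,3S,4E)-2-[(1S,5S,6R)-5-[(tert-butyldimethylsilyl)oxy]-6-methylcyclohex-2-en-1-yl]-3-[(1Z)-1-iodoprop-1-en-2-yl]-4-methylhex-4-enoate | C/C=C(\C)[C@@H](/C(C)=C\I)[C@@H](C(=O)O[Si](C)(C)C)[C@H]1C=CC[C@H](O[Si](C)(C)C(C)(C)C)[C@@H]1C | intermediate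
30 | (2S,3S,4E)-2-[(1S,5S,6R)-5-[(tert-butyldimethylsilyl)oxy]-6-methylcyclohex-2-en-1-yl]-3-[(1Z)-1-iodoprop-1-en-2-yl]-4-methylhex-4-enoic acid | C/C=C(\C)[C@@H](/C(C)=C\I)[C@@H](C(=O)O)[C@H]1C=CC[C@H](O[Si](C)(C)C(C)(C)C)[C@@H]1C | intermediate
31 | (trimethylsilyl)diazomethane | C[Si](C)(C)C=[N+]=[N-] | starting material
32 | methyl (2S,3S,4E)-2-[(1S,5S,6R)-5-[(tert-butyldimethylsilyl)oxy]-6-methylcyclohex-2-en-1-yl]-3-[(1Z)-1-iodoprop-1-en-2-yl]-4-methylhex-4-enoate | C/C=C(\C)[C@@H](/C(C)=C\I)[C@@H](C(=O)OC)[C@H]1C=CC[C@H](O[Si](C)(C)C(C)(C)C)[C@@H]1C | intermediate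
33 | methyl (1S,2S,4aS,7S,8R,8aS)-2-[(2E)-but-2-en-2-yl]-7-[(tert-butyldimethylsilyl)oxy]-3,8-dimethyl-1,2,4a,7,8,8a-hexahydronaphthalene-1-carboxylate | C/C=C(\C)[C@H]1C(C)=C[C@H]2C=C[C@H](O[Si](C)(C)C(C)(C)C)[C@H](C)[C@H]2[C@@H]1C(=O)OC | intermediate
34 | methyl (1S,2S,4aS,7S,8R,8aS)-2-[(2E)-but-2-en-2-yl]-7-[(tert-butyldimethylsilyl)oxy]-3,8-dimethyl-1,2,4a,5,6,7,8,8a-octahydronaphthalene-1-carboxylate | C/C=C(\C)[C@H]1C(C)=C[C@H]2CC[C@H](O[Si](C)(C)C(C)(C)C)[C@H](C)[C@H]2[C@@H]1C(=O)OC | intermediate
35 | [(1S,2S,4aS,7S,8R,8aR)-2-[(2E)-but-2-en-2-yl]-7-[(tert-butyldimethylsilyl)oxy]-3,8-dimethyl-1,2,4a,5,6,7,8,8a-octahydronaphthalen-1-yl]methanol | C/C=C(\C)[C@H]1C(C)=C[C@H]2CC[C@H](O[Si](C)(C)C(C)(C)C)[C@H](C)[C@H]2[C@@H]1CO | intermediate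
36 | (1S,2S,4aS,7S,8R,8aS)-2-[(2E)-but-2-en-2-yl]-7-[(tert-butyldimethylsilyl)oxy]-3,8-dimethyl-1,2,4a,5,6,7,8,8a-octahydronaphthalene-1-carbaldehyde | C/C=C(\C)[C@H]1C(C)=C[C@H]2CC[C@H](O[Si](C)(C)C(C)(C)C)[C@H](C)[C@H]2[C@@H]1C=O | intermediate
37 | ethyl (2E)-4-(diethoxyphosphoryl)but-2-enoate | CCOC(=O)/C=C/CP(=O)(OCC)OCC | starting material
38 | ethyl (2E,4E)-5-[(1S,2S,4aS,7S,8R,8aR)-2-[(2E)-but-2-en-2-yl]-7-[(tert-butyldimethylsilyl)oxy]-3,8-dimethyl-1,2,4a,5,6,7,8,8a-octahydronaphthalen-1-yl]penta-2,4-dienoate | C/C=C(\C)[C@H]1C(C)=C[C@H]2CC[C@H](O[Si](C)(C)C(C)(C)C)[C@H](C)[C@H]2[C@@H]1/C=C/C=C/C(=O)OCC | intermediate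
39 | ethyl (2E,4E)-5-[(1S,2S,4aS,7S,8R,8aR)-2-[(2E)-but-2-en-2-yl]-7-hydroxy-3,8-dimethyl-1,2,4a,5,6,7,8,8a-octahydronaphthalen-1-yl]penta-2,4-dienoate | C/C=C(\C)[C@H]1C(C)=C[C@H]2CC[C@H](O)[C@H](C)[C@H]2[C@@H]1/C=C/C=C/C(=O)OCC | intermediate
40 | sulfur trioxide–pyridine complex | O=S(=O)([O-])[n+]1ccccc1 | starting material
41 | ethyl (2E,4E)-5-[(1S,2S,4aS,7S,8R,8aR)-2-[(2E)-but-2-en-2-yl]-3,8-dimethyl-7-(sulfooxy)-1,2,4a,5,6,7,8,8a-octahydronaphthalen-1-yl]penta-2,4-dienoate | C/C=C(\C)[C@H]1C(C)=C[C@H]2CC[C@H](OS(=O)(=O)O)[C@H](C)[C@H]2[C@@H]1/C=C/C=C/C(=O)OCC | intermediate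
42 | (2E,4E)-5-[(1S,2S,4aS,7S,8R,8aR)-2-[(2E)-but-2-en-2-yl]-3,8-dimethyl-7-(sulfooxy)-1,2,4a,5,6,7,8,8a-octahydronaphthalen-1-yl]penta-2,4-dienoic acid | C/C=C(\C)[C@H]1C(C)=C[C@H]2CC[C@H](OS(=O)(=O)O)[C@H](C)[C@H]2[C@@H]1/C=C/C=C/C(=O)O | target

## Step count and least certain steps

Total step count: 21. Longest linear sequence: 18 steps (steps 1–7 and 11–21); the dienol branch (steps 8–10) is 3 steps.

**Step 14 (key step).** The most likely failure is walking of the new alkene toward C7 by re-addition of the hydridopalladium species, which would end in a silyl enol ether. A second risk is slow insertion, because the reactive conformer needs the C9 side chain and the C8 methyl both axial, which would leave time for protodeiodination. The fallback changes the bond-forming mechanism and keeps the same bond: it sets out from 32 and comes back at 34. Tributyltin hydride and azobisisobutyronitrile in benzene at 80 °C under slow addition would generate the alkenyl radical at C3, which closes 6-exo onto C4 on the tethered face (again cis-fused). The C5 radical is then reduced by the stannane, so ring B is delivered saturated and step 15 is skipped; this fallback makes no new compound (none, F0).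

**Step 12.** The most likely failure is incomplete control of ketene acetal geometry (leakage through the E(O) enolate, or through a boat transition state), which would erode the configuration at C10. A lesser risk is attack of the amide base on the alkenyl iodide. The fallback replaces kinetic control by thermodynamic control at C10; it sets out from 26 and comes back at 33. The C10 epimer (2R,3S,4E)-2-[(1S,5S,6R)-5-[(tert-butyldimethylsilyl)oxy]-6-methylcyclohex-2-en-1-yl]-3-[(1Z)-1-iodoprop-1-en-2-yl]-4-methylhex-4-enoic acid F1 would be methylated as in step 13 to its methyl ester F2 and cyclised as in step 14 to methyl (1R,2S,4aS,7S,8R,8aS)-2-[(2E)-but-2-en-2-yl]-7-[(tert-butyldimethylsilyl)oxy]-3,8-dimethyl-1,2,4a,7,8,8a-hexahydronaphthalene-1-carboxylate F3. NaOMe in MeOH at 60 °C should then equilibrate C10 toward 33, because only in 33 can the C1 substituent, the C10 ester and the C9–C8 bond all be equatorial on ring A. In the epimer the ester is either axial and syn to C5, or the ring must flip and place the butenyl group and C8 in a 1,3-diaxial relationship.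

**Step 3.** The most likely failure is loss of the dimethyl ketal to the Lewis-acidic borane, or incomplete transposition (simple 1,2- or 1,4-reduction). The fallback removes the carbonyl through an enol triflate; it sets out from 5 and comes back at 9. H2 over Pd/C in EtOAc would saturate the enone to methyl 2-[(1R,6R)-5,5-dimethoxy-6-methyl-2-oxocyclohexyl]acetate F4. Kinetic enolisation away from the substituted C9 (KN(SiMe3)2, THF, −78 °C) and trapping with N-phenylbis(trifluoromethanesulfonimide) would give methyl 2-[(1R,6R)-5,5-dimethoxy-6-methyl-2-{[(trifluoromethyl)sulfonyl]oxy}cyclohex-2-en-1-yl]acetate F5. Pd(OAc)2, PPh3, Bu3N and HCO2H in DMF at 60 °C would then reduce the C–O bond and leave the C4=C5 alkene of 9.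

**Step 5.** The most likely failure is poor facial selectivity, since the half-chair of a cyclohex-3-enone offers the bulky hydride less bias than a cyclohexanone. Base-induced conjugation of the β,γ-alkene is a second risk. The fallback sets C7 by inversion; it sets out from 11 and comes back at 12. NaBH4 in MeOH at −40 °C should give mainly the equatorial alcohol methyl 2-[(1S,5R,6R)-5-hydroxy-6-methylcyclohex-2-en-1-yl]acetate F6. A Mitsunobu reaction (4-nitrobenzoic acid, PPh3, diisopropyl azodicarboxylate, THF) would invert C7 to methyl 2-[(1S,5S,6R)-6-methyl-5-[(4-nitrobenzoyl)oxy]cyclohex-2-en-1-yl]acetate F7, and K2CO3 in MeOH would release 12.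

## Further compounds

F0 | step 14 | none | none
F1 | step 12 | (2R,3S,4E)-2-[(1S,5S,6R)-5-[(tert-butyldimethylsilyl)oxy]-6-methylcyclohex-2-en-1-yl]-3-[(1Z)-1-iodoprop-1-en-2-yl]-4-methylhex-4-enoic acid | C/C=C(\C)[C@@H](/C(C)=C\I)[C@H](C(=O)O)[C@H]1C=CC[C@H](O[Si](C)(C)C(C)(C)C)[C@@H]1C
F2 | step 12 | methyl (2R,3S,4E)-2-[(1S,5S,6R)-5-[(tert-butyldimethylsilyl)oxy]-6-methylcyclohex-2-en-1-yl]-3-[(1Z)-1-iodoprop-1-en-2-yl]-4-methylhex-4-enoate | C/C=C(\C)[C@@H](/C(C)=C\I)[C@H](C(=O)OC)[C@H]1C=CC[C@H](O[Si](C)(C)C(C)(C)C)[C@@H]1C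
F3 | step 12 | methyl (1R,2S,4aS,7S,8R,8aS)-2-[(2E)-but-2-en-2-yl]-7-[(tert-butyldimethylsilyl)oxy]-3,8-dimethyl-1,2,4a,7,8,8a-hexahydronaphthalene-1-carboxylate | C/C=C(\C)[C@H]1C(C)=C[C@H]2C=C[C@H](O[Si](C)(C)C(C)(C)C)[C@H](C)[C@H]2[C@H]1C(=O)OC
F4 | step 3 | methyl 2-[(1R,6R)-5,5-dimethoxy-6-methyl-2-oxocyclohexyl]acetate | COC(=O)C[C@H]1C(=O)CCC(OC)(OC)[C@@H]1C
F5 | step 3 | methyl 2-[(1R,6R)-5,5-dimethoxy-6-methyl-2-{[(trifluoromethyl)sulfonyl]oxy}cyclohex-2-en-1-yl]acetate | COC(=O)C[C@H]1C(OS(=O)(=O)C(F)(F)F)=CCC(OC)(OC)[C@@H]1C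
F6 | step 5 | methyl 2-[(1S,5R,6R)-5-hydroxy-6-methylcyclohex-2-en-1-yl]acetate | COC(=O)C[C@H]1C=CC[C@@H](O)[C@@H]1C
F7 | step 5 | methyl 2-[(1S,5S,6R)-6-methyl-5-[(4-nitrobenzoyl)oxy]cyclohex-2-en-1-yl]acetate | COC(=O)C[C@H]1C=CC[C@H](OC(=O)c2ccc(cc2)[N+](=O)[O-])[C@@H]1C
A1 | alternative 1 | 7-[(2E)-but-2-en-2-yl]-8-{[(tert-butyldimethylsilyl)oxy]methyl}-2-ethenyl-1,3-dimethylbicyclo[2.2.2]oct-5-en-2-ol (configuration as in the SMILES; ethenyl group on the side of the C5=C6 bridge) | C/C=C(\C)[C@H]1[C@]2(C)C=C[C@H]([C@@H]1CO[Si](C)(C)C(C)(C)C)[C@@H](C)[C@@]2(O)C=C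
A2 | alternative 1 | cis-fused 7-[(2E)-but-2-en-2-yl]-8-{[(tert-butyldimethylsilyl)oxy]methyl}-1,6-dimethyl-3,4,4a,7,8,8a-hexahydronaphthalen-2(1H)-one (configuration as in the SMILES) | C/C=C(\C)[C@H]1C(C)=C[C@H]2CCC(=O)[C@H](C)[C@H]2[C@@H]1CO[Si](C)(C)C(C)(C)C
A3 | alternative 2 | 4,4-dimethoxy-2-methylcyclohexa-2,5-dien-1-one | CC1=CC(OC)(OC)C=CC1=O
A4 | alternative 2 | (1E)-1-methoxy-3-[(trimethylsilyl)oxy]buta-1,3-diene | CO/C=C/C(=C)O[Si](C)(C)C
A5 | alternative 2 | cis-4,4-dimethoxy-2-methyl-4a,5-dihydronaphthalene-1,6(4H,8aH)-dione (configuration as in the SMILES) | CC1=CC(OC)(OC)[C@@H]2CC(=O)C=C[C@@H]2C1=O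
A6 | alternative 3 | 4-[(1Z,4E)-3-[(2E)-but-2-en-2-yl]-2-methyl-6-(trimethylsilyl)hexa-1,4-dien-1-yl]-2-methylcyclohex-2-en-1-one (configuration as in the SMILES) | C/C=C(\C)[C@H](/C=C/C[Si](C)(C)C)/C(C)=C\[C@H]1CCC(=O)C(C)=C1
A7 | alternative 3 | cis-fused 7-[(2E)-but-2-en-2-yl]-8-ethenyl-1,6-dimethyl-3,4,4a,7,8,8a-hexahydronaphthalen-2(1H)-one (configuration as in the SMILES) | C/C=C(\C)[C@H]1C(C)=C[C@H]2CCC(=O)[C@H](C)[C@H]2[C@@H]1C=C
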